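Links are the product we want, and the number asked of each flask is their share of all that became links, rings or isomer of the product.

| flask | first end groups | second end groups | remark | time |
|---|---|---|---|---|
| eta | 0.20 M | 0.22 M | run made earlier |  |
| alpha | 0.10 M | 0.22 M | run made earlier |  |
| zeta | 0.15 M | 0.22 M | run made earlier |  |
| south | 0.20 M (fed, over 2.00 h) | 0.220 M | a stirred flask in which first end groups is dosed at a steady rate over 2.00 h without added volume, worked up at 2.0 h | 2.0 h |
| west | 0.20 M | 0.220 M (fed, over 2.00 h) | all but second end groups at the start; second end groups goes in evenly over 2.00 h, the run ends at 2.0 h | 2.0 h |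
| south-west | 0.20 M | 0.220 M | everything together in a closed stirred flask, run for 2.0 h | 2.0 h |
| north-east | 0.20 M | 0.220 M | a single well-mixed tank run continuously and read at steady state, 2.0 h in it on average |  |

| run | time / min | links / % | rings / % |
|---|---|---|---|
| eta | 15.0 | 25.6 | 3.9 |
| eta | 30.0 | 38.6 | 5.7 |
| eta | 50.0 | 46.5 | 7.8 |
| eta | 60.0 | 48.4 | 9.1 |
| eta | 80.0 | 52.0 | 10.4 |
| eta | 90.0 | 52.4 | 11.3 |
| eta | 120 | 54.7 | 11.8 |
| alpha | 4.00 | 8.7 | 1.3 |
| alpha | 12.0 | 23.2 | 2.2 |
| alpha | 20.0 | 32.9 | 4.6 |
| alpha | 30.0 | 42.7 | 6.3 |
| alpha | 40.0 | 48.3 | 6.5 |
| alpha | 60.0 | 56.6 | 8.7 |
| alpha | 80.0 | 60.5 | 9.7 |
| zeta | 4.00 | 9.5 | 0.8 |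
| zeta | 12.0 | 22.4 | 2.7 |
| zeta | 20.0 | 32.2 | 3.5 |
| zeta | 30.0 | 40.4 | 6.3 |
| zeta | 40.0 | 46.2 | 6.3 |
| zeta | 60.0 | 52.9 | 7.8 |
| zeta | 80.0 | 55.8 | 9.4 |

(standard deviation of a reading: 0.5 percentage points)

- the stated concentrations are those of everything mixed, before any reaction; amounts are the same in each set-up
- the feed brings no volume worth counting
- the earlier runs were made in a closed, stirred flask

- the set-up with the highest share of links in all that became links or rings or isomer of the product, at the outlet or at the end ("none" if the first two lie within 2 percentage points) (south / west / south-west / north-east / none)
- share of links in all that became links or rings or isomer of the product, at the outlet or at the end, south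
- share of links in all that became links or rings or isomer of the product, at the outlet or at the end, west
- share of links in all that became links or rings or isomer of the product, at the outlet or at the end, south-west
- share of links in all that became links or rings or isomer of the product, at the outlet or at the end, north-east

We count turnovers, starting with the uptake of first end groups. In the alpha run 25.4% of the first end groups read as links and rings at 12.0 min. That reading gives first end groups a lifetime of 41.0 min with second end groups near their full charge, or 2.93 turnovers in 2.0 h.

Next come rings. At 40.0 min the alpha and zeta runs together show 7.38 links per ring, with second end groups averaging 0.848 of their charge. Rings read 9.1% in eta and 8.7% in alpha at 60.0 min, so we take their rate to follow first end groups and not second end groups. Our rule is then: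

links per ring = F × (mean fraction of the second end groups' charge present)

The reading 8.70 is F, a selectivity factor: the links made per ring with second end groups at 0.220 M. Against rings alone, first end groups thus have a lifetime of about 357 min, longer than the one above, which is 0.336 turnovers. Isomer is not read; we assume it comes from links and count it with them in the rule, although F as read here holds links alone.

If 0.5 of the first end groups have reacted by the end, the fraction of the second end groups' charge present there is 0.545. We take the mean halfway between start and end: in south the level falls from the full charge to that fraction, and in west it rises from zero to it. Our own reckoning is: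

south: mean fraction 0.773, giving 6.73 links per ring

west: mean fraction 0.273, giving 2.38 links per ring

These ratios are our own and are not the shares asked for. The forecast gives 72% for south, 64% for west, 69% for south-west and 62% for north-east, and concludes “South leads, though narrowly”.

The flask gives 74.6% for south, 56.7% for west, 66.8% for south-west and 65.2% for north-east, so south leads. West stands 7.3 percentage points below the forecast, ending with 35.3% links and 21.1% rings. With 43% of its second end groups left, the mean fraction, halfway from zero, is 0.217 and F gives 1.89 links per ring. The west flask itself, links plus isomer over rings, holds 1.95.

    first end groups + second end groups → links (k = 0.110 L mol⁻¹ min⁻¹)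
    first end groups + second end groups → rings, rate k2*[first end groups] as long as [second end groups] is above zero (k = 0.00250 min⁻¹)
    links ⇌ isomer of the product (K = 0.470, k = 0.00420 min⁻¹)

Now take the south flask with 0.88 M of second end groups. Reckoning as if all 0.20 M had reacted, the mean level is 3.55 times 0.220 M, and F gives 30.9 links per ring. That flask holds 34.6, links plus isomer over rings, with a share of links of 82.5%.

The earlier runs and the new flask stem from a simulated flask from invented constants, noise included.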